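We chose to judge these flasks by one measure instead of by their recipes, which read very differently.

| flask | starting complex | incoming ligand | temperature | remark | time |
|---|---|---|---|---|---|
| alder | 5 mM (fed, over 15 s) | 0.82 equiv | 45 °C | run made earlier |  |
| elm | 5 mM (fed, over 15 s) | 2.3 equiv | 56 °C | run made earlier |  |
| gamma | 5.0 mM | 3.60 equiv | 50 °C | everything together at the start | 1.2 min |
| zeta | 5.0 mM (fed, over 15 s) | 1.20 equiv | 50 °C |  | 4.0 min |

| run | time / s | complex with three exchanged / % | starting complex / % |
|---|---|---|---|
| alder | 10.0 | 0.6 | 63.6 |
| alder | 15.0 | 0 | 94.7 |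
| alder | 20.0 | 0.5 | 93.3 |
| alder | 30.0 | 1.1 | 87.6 |
| alder | 50.0 | 1.1 | 78.7 |
| alder | 80.0 | 0.5 | 69.5 |
| alder | 120 | 0.8 | 59.1 |
| elm | 15.0 | 1.4 | 78.2 |
| elm | 30.0 | 1.9 | 45.2 |
| elm | 50.0 | 6.0 | 25.1 |
| elm | 60.0 | 6.7 | 21.6 |
| elm | 80.0 | 8.4 | 15.0 |
| elm | 90.0 | 10.7 | 11.9 |
| elm | 120 | 10.6 | 7.7 |

(standard deviation of a reading: 1 percentage point)

- the analysis behind the earlier runs scatters by 1 percentage point, standard deviation
- percentages count the whole charge, also what has not yet gone in

1. which of the two ends with the higher amount of complex with three exchanged, in percent of the starting complex charged ("neither" if they lie within 2 percentage points) (gamma / zeta / neither)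
2. complex with three exchanged at the end, in percent of the starting complex charged, gamma
3. complex with three exchanged at the end, in percent of the starting complex charged, zeta

For gamma the charge and the time give 21.6 mM·min, and this ligand dose, the charged c(incoming ligand) multiplied by the time, is the quantity of a pseudo-first-order reckoning: at one temperature, and while c(incoming ligand) holds at its charge, the logarithm of charged over remaining starting complex grows in step with the dose. Zeta collects 24.0 mM·min, a factor of 1.11 on gamma, and by its last reading the elm run had collected 23.0 mM·min, with 7.7% starting complex and 10.6% complex with three exchanged, though at 56 °C, which is hotter than 50 °C.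

So the doses lie together, but a dose is reckoned on the charge, and the charge has to pay. Counting 3 exchanges per complex, gamma's 3.60 equiv pays for 1.20 times its starting complex and zeta's 1.20 equiv for 0.400 times, which makes incoming ligand the limiting reagent in zeta, so we expect c(incoming ligand) to fall far below its charge there and the dose reckoned on the charge to overstate what zeta receives. We therefore expect zeta to stand well below elm's reading, and gamma, cooler than elm but with more equivalents of incoming ligand, near or above it.

The forecast, made from these runs, says gamma, with 12% for gamma and 4.5% for zeta, and holds that “1.2 equiv runs out of ligand”.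

The flask gives gamma, with 17.7% in gamma and 3.84% in zeta.

    starting complex + incoming ligand → leaving ligand + complex with one exchanged (k = 2.40 M⁻¹ s⁻¹, Ea = 65.0 kJ mol⁻¹)
    complex with one exchanged + incoming ligand → leaving ligand + complex with two exchanged (k = 4.50 M⁻¹ s⁻¹, Ea = 40.0 kJ mol⁻¹)
    complex with two exchanged + incoming ligand → leaving ligand + complex with three exchanged (k = 1.30 M⁻¹ s⁻¹, Ea = 35.0 kJ mol⁻¹)
    complex with three exchanged + incoming ligand → leaving ligand + complex with four exchanged (k = 0.900 M⁻¹ s⁻¹, Ea = 65.0 kJ mol⁻¹)
    starting complex + complex with two exchanged → side product A (k = 1.80 M⁻¹ s⁻¹, Ea = 45.0 kJ mol⁻¹)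
    complex with two exchanged → decomposed reagent (k = 0.0100 s⁻¹, Ea = 97.0 kJ mol⁻¹)
    complex with one exchanged → side product B (k = 0.00570 s⁻¹, Ea = 98.0 kJ mol⁻¹)
    (constants at 50 °C)

Gamma's dose brought the logarithm of charged over remaining starting complex to 2.25, while zeta's dose, though larger, brought it to 1.33, and at the end gamma keeps 49% of its incoming ligand and zeta 11%. The run with incoming ligand held at its charge shows what this costs: zeta then ends at 14.6% instead of 3.84%, so the using up of incoming ligand takes 11 percentage points from zeta, one effect and not the whole of the difference.

The neighbour flask that repeats zeta with 12 mM of starting complex, equivalents and time held, has a dose of 57.6 mM·min, a factor of 2.40 on zeta, yet its equivalents still pay for 0.400 times its starting complex. Computed, this neighbour ends with 1.5% of its incoming ligand, 18% starting complex and 5.43% complex with three exchanged.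

The data are calculated from invented constants; the scatter is artificial.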